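## Retrosynthetic overview

1. The esters go on last: the target comes from the 4α,6α,10α-triol (C6 aroylation, C10 tigloylation, phenol release); the saturated five-membered ring comes from diimide reduction of a C2=C3 alkene.
2. The seven-membered ring is formed second, by ring-closing metathesis across C8=C9 between a C10 vinyl carbinol and a methallyl arm on C6; the vinyl carbinol is made from a glyceraldehyde-derived diol via a terminal epoxide and a sulfonium ylide.
3. The five-membered ring is formed first, by ring-closing metathesis across C2=C3 after a chelation-controlled vinyl addition to a C4 isopropyl ketone released from a β-lactone.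
4. The key C1–C5 bond (quaternary C1 next to C5) is made by a dianionic Ireland–Claisen [3,3] rearrangement of a β-hydroxy allylic ester.
5. That ester is assembled from ethyl (R)-4-chloro-3-hydroxybutanoate (brings C6) and (R)-glyceraldehyde acetonide (brings C10).

Assumption: the SMILES is taken as drawn (E-2-methylbut-2-enoate, trans ring fusion, 4-OH cis to H-5); locants follow daucane numbering (C1 = C(CH3) ring fusion, C4 = C(OH)iPr, C5 = ring-fusion CH, C6 = aroyloxy carbon, C8 = C(CH3)=, C10 = tigloyloxy carbon); commercial reagents that only deliver a fragment are given with SMILES on the reagent line and carry no compound number.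

## Route

Step 1
Reactants: 1 ethyl (3R)-4-chloro-3-hydroxybutanoate
Product: 2 ethyl 2-[(2R)-oxiran-2-yl]acetate
Conditions: Ag2O, 1,2-dimethoxyethane, 60 °C, dark
Reagents that add atoms: none
Why: Silver-assisted intramolecular Williamson etherification closes the epoxide through the hydroxyl oxygen, so the C–O bond at the stereocentre (future C6) is never broken and the neutral conditions avoid base-induced opening to the 4-hydroxycrotonate.

Step 2
Reactants: 2 ethyl 2-[(2R)-oxiran-2-yl]acetate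
Product: 3 ethyl (3S)-3-hydroxy-5-methylhex-5-enoate
Conditions: isopropenylMgBr, CuI (10 mol %), THF, −40 °C; aq NH4Cl
Reagents that add atoms: isopropenylmagnesium bromide, CC(=C)[Mg]Br
Why: Copper-catalysed Grignard opening of the terminal epoxide (SN2 at the CH2 carbon) outruns addition to the ester at −40 °C and installs the methallyl arm (C7, C8 and its methyl) without touching the carbinol stereocentre.

Step 3
Reactants: 4 (4R)-2,2-dimethyl-1,3-dioxolane-4-carbaldehyde
Product: 5 (4S)-4-ethynyl-2,2-dimethyl-1,3-dioxolane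
Conditions: dimethyl (1-diazo-2-oxopropyl)phosphonate, K2CO3, MeOH, 0 °C to rt
Reagents that add atoms: dimethyl (1-diazo-2-oxopropyl)phosphonate, COP(=O)(OC)C(=[N+]=[N-])C(C)=O
Why: Seyferth–Gilbert homologation in its Ohira–Bestmann form converts the aldehyde into the terminal alkyne under mild carbonate conditions, the adjacent acetal stereocentre (future C10) being retained.

Step 4
Reactants: 5 (4S)-4-ethynyl-2,2-dimethyl-1,3-dioxolane
Product: 7 (2E)-3-[(4S)-2,2-dimethyl-1,3-dioxolan-4-yl]but-2-en-1-ol, via alkenylalane 6 (not isolated)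
Conditions: Me3Al, Cp2ZrCl2 (20 mol %), CH2Cl2, 0 °C to rt; then n-BuLi, THF, −78 °C; (CH2O)n, −78 °C to rt; aq Rochelle salt
Reagents that add atoms: trimethylaluminium, C[Al](C)C; paraformaldehyde (formaldehyde), C=O
Why: Negishi zirconium-catalysed carboalumination adds CH3 and Al syn across the alkyne with methyl on the internal carbon, and the derived alanate is hydroxymethylated with retention, so the E-trisubstituted allylic alcohol (CH2OH cis to CH3) results.

Step 5
Reactants: 3 ethyl (3S)-3-hydroxy-5-methylhex-5-enoate; 7 (2E)-3-[(4S)-2,2-dimethyl-1,3-dioxolan-4-yl]but-2-en-1-ol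
Product: 8 (2E)-3-[(4S)-2,2-dimethyl-1,3-dioxolan-4-yl]but-2-en-1-yl (3S)-3-hydroxy-5-methylhex-5-enoate
Conditions: Ti(OEt)4 (10 mol %), toluene, 110 °C, 4 Å sieves (removal of EtOH)
Reagents that add atoms: none
Why: Titanate-catalysed transesterification of the β-hydroxy ester, driven by removal of ethanol, joins the two chiral-pool fragments under neutral conditions that leave the acetonide, both alkenes and both stereocentres untouched.

Step 6
Reactants: 8 (2E)-3-[(4S)-2,2-dimethyl-1,3-dioxolan-4-yl]but-2-en-1-yl (3S)-3-hydroxy-5-methylhex-5-enoate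
Product: 9 (2S,3S)-2-{(2S)-2-[(4S)-2,2-dimethyl-1,3-dioxolan-4-yl]but-3-en-2-yl}-3-hydroxy-5-methylhex-5-enoic acid
Conditions: LDA (2.3 equiv), THF, −78 °C, then 50 °C; 10% citric acid
Reagents that add atoms: none
Why: In this dianionic Ireland–Claisen [3,3]-sigmatropic rearrangement the lithium-chelated alkoxide–enolate (C6 cis to the enolate oxygen) accepts the allyl unit through a chair transition state on the face anti to C7 of the chelate (C5 anti to the C6 hydroxyl, as in Fráter–Seebach alkylation), and the E-alkene (CH3 axial, dioxolanyl equatorial, new bond anti to the dioxolane C–O) fixes the quaternary C1 relative to C5.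

Step 7
Reactants: 9 (2S,3S)-2-{(2S)-2-[(4S)-2,2-dimethyl-1,3-dioxolan-4-yl]but-3-en-2-yl}-3-hydroxy-5-methylhex-5-enoic acid
Product: 10 (3S,4S)-3-{(2S)-2-[(4S)-2,2-dimethyl-1,3-dioxolan-4-yl]but-3-en-2-yl}-4-(2-methylprop-2-en-1-yl)oxetan-2-one
Conditions: PhSO2Cl, pyridine, 0 °C
Reagents that add atoms: none
Why: In this Adam β-lactonisation the carboxyl group is activated as its mixed sulfonic anhydride and attacked by the C6 hydroxyl, so C6 is retained and the hindered acid becomes a strained, easily opened acyl donor.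

Step 8
Reactants: 10 (3S,4S)-3-{(2S)-2-[(4S)-2,2-dimethyl-1,3-dioxolan-4-yl]but-3-en-2-yl}-4-(2-methylprop-2-en-1-yl)oxetan-2-one
Product: 12 (3R,4S,5S)-4-{(2S)-2-[(4S)-2,2-dimethyl-1,3-dioxolan-4-yl]but-3-en-2-yl}-7-methyl-3-(propan-2-yl)octa-1,7-diene-3,5-diol, via β-hydroxy ketone 11 (not isolated)
Conditions: iPrMgCl (1.1 equiv), THF, −78 °C; then vinylMgBr (3 equiv), −78 to −20 °C; aq NH4Cl
Reagents that add atoms: isopropylmagnesium chloride, CC(C)[Mg]Cl; vinylmagnesium bromide, C=C[Mg]Br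
Why: Grignard acyl substitution opens the β-lactone to the magnesium aldolate of the isopropyl ketone, and chelation-controlled (Cram-chelate, Felkin-consistent) 1,2-addition of the vinyl Grignard anti to the quaternary C1 group of the six-membered chelate places vinyl syn to H-5 and isopropyl syn to C1, which is the required C4 configuration.

Step 9
Reactants: 12 (3R,4S,5S)-4-{(2S)-2-[(4S)-2,2-dimethyl-1,3-dioxolan-4-yl]but-3-en-2-yl}-7-methyl-3-(propan-2-yl)octa-1,7-diene-3,5-diol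
Product: 13 (1R,4S,5S)-4-[(4S)-2,2-dimethyl-1,3-dioxolan-4-yl]-5-[(1S)-1-hydroxy-3-methylbut-3-en-1-yl]-4-methyl-1-(propan-2-yl)cyclopent-2-en-1-ol
Conditions: second-generation Grubbs catalyst RuCl2(=CHPh)(PCy3)(H2IMes) (5 mol %), CH2Cl2 (5 mM), 40 °C
Reagents that add atoms: none
Why: Ring-closing metathesis of the two monosubstituted vinyl groups on C1 and C4 (five-membered ring, helped by the allylic hydroxyl and gem-disubstitution) is much faster than closure onto the 1,1-disubstituted methallyl group, and no stereocentre is involved.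

Step 10
Reactants: 13 (1R,4S,5S)-4-[(4S)-2,2-dimethyl-1,3-dioxolan-4-yl]-5-[(1S)-1-hydroxy-3-methylbut-3-en-1-yl]-4-methyl-1-(propan-2-yl)cyclopent-2-en-1-ol
Product: 14 (1S)-1-{(1S,4R,5S)-4-hydroxy-5-[(1S)-1-hydroxy-3-methylbut-3-en-1-yl]-1-methyl-4-(propan-2-yl)cyclopent-2-en-1-yl}ethane-1,2-diol
Conditions: PPTS (20 mol %), MeOH, 40 °C
Reagents that add atoms: none
Why: Acid-catalysed transacetalisation with methanol removes the terminal acetonide under conditions mild enough for the tertiary allylic alcohol.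

Step 11
Reactants: 14 (1S)-1-{(1S,4R,5S)-4-hydroxy-5-[(1S)-1-hydroxy-3-methylbut-3-en-1-yl]-1-methyl-4-(propan-2-yl)cyclopent-2-en-1-yl}ethane-1,2-diol
Product: 16 (1R,4S,5S)-5-[(1S)-1-hydroxy-3-methylbut-3-en-1-yl]-4-methyl-4-[(2S)-oxiran-2-yl]-1-(propan-2-yl)cyclopent-2-en-1-ol, via primary tosylate 15 (not isolated)
Conditions: Bu2SnO (5 mol %), TsCl (1.05 equiv), Et3N, CH2Cl2, 0 °C; then K2CO3, MeOH, 0 °C to rt
Reagents that add atoms: none
Why: Tin-mediated regioselective sulfonylation of the primary hydroxyl of the 1,2-diol followed by intramolecular Williamson closure by the C10 alkoxide gives the terminal epoxide with retention at C10, since only the C9–O bond is exchanged.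

Step 12
Reactants: 16 (1R,4S,5S)-5-[(1S)-1-hydroxy-3-methylbut-3-en-1-yl]-4-methyl-4-[(2S)-oxiran-2-yl]-1-(propan-2-yl)cyclopent-2-en-1-ol
Product: 17 (1R,4S,5S)-5-[(1S)-1-hydroxy-3-methylbut-3-en-1-yl]-4-[(1R)-1-hydroxyprop-2-en-1-yl]-4-methyl-1-(propan-2-yl)cyclopent-2-en-1-ol
Conditions: Me3S+ I− (6 equiv), n-BuLi (5.5 equiv), THF, −10 °C to rt
Reagents that add atoms: trimethylsulfonium iodide, C[S+](C)C.[I-]
Why: Sulfonium-ylide homologation (Corey–Chaykovsky-type attack of the ylide at the epoxide CH2, then base-induced loss of dimethyl sulfide from the γ-oxido sulfonium salt) turns the terminal epoxide into the one-carbon-longer allylic alcohol without touching C10.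

Step 13
Reactants: 17 (1R,4S,5S)-5-[(1S)-1-hydroxy-3-methylbut-3-en-1-yl]-4-[(1R)-1-hydroxyprop-2-en-1-yl]-4-methyl-1-(propan-2-yl)cyclopent-2-en-1-ol
Product: 18 (3R,3aS,4S,8R,8aS)-6,8a-dimethyl-3-(propan-2-yl)-3,3a,4,5,8,8a-hexahydroazulene-3,4,8-triol
Conditions: second-generation Hoveyda–Grubbs catalyst RuCl2(=CH-C6H4-2-OiPr)(H2IMes) (10 mol %), toluene (2 mM), 80 °C
Reagents that add atoms: none
Why: Ring-closing metathesis between the C10 vinyl carbinol and the methallyl group closes the seven-membered ring as its trisubstituted C8=C9 alkene, and the trans relationship of the two tethers on the cyclopentene, fixed in step 6, gives the trans-fused hydroazulene.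

Step 14
Reactants: 18 (3R,3aS,4S,8R,8aS)-6,8a-dimethyl-3-(propan-2-yl)-3,3a,4,5,8,8a-hexahydroazulene-3,4,8-triol
Product: 19 (3S,3aS,4S,8R,8aS)-6,8a-dimethyl-3-(propan-2-yl)-1,2,3,3a,4,5,8,8a-octahydroazulene-3,4,8-triol
Conditions: 2-nitrobenzenesulfonohydrazide, Et3N, CH2Cl2, 25 °C
Reagents that add atoms: none
Why: Diimide reduction (concerted syn hydrogen transfer from HN=NH generated in situ) saturates the cis-disubstituted cyclopentene much faster than the trisubstituted C8=C9 alkene and creates no stereocentre.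

Step 15
Reactants: 19 (3S,3aS,4S,8R,8aS)-6,8a-dimethyl-3-(propan-2-yl)-1,2,3,3a,4,5,8,8a-octahydroazulene-3,4,8-triol
Product: 20 (3S,3aS,4S,8R,8aS)-3,8-dihydroxy-6,8a-dimethyl-3-(propan-2-yl)-1,2,3,3a,4,5,8,8a-octahydroazulen-4-yl 4-(acetyloxy)benzoate
Conditions: 4-acetoxybenzoyl chloride (1.05 equiv), pyridine, DMAP (5 mol %), CH2Cl2, −20 °C
Reagents that add atoms: 4-acetoxybenzoyl chloride, CC(=O)Oc1ccc(cc1)C(Cl)=O
Why: In this DMAP-catalysed site-selective acylation the equatorial C6 hydroxyl reacts ahead of the pseudo-axial, neopentylic C10 hydroxyl and the tertiary C4 hydroxyl, with retention at C6.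

Step 16
Reactants: 20 (3S,3aS,4S,8R,8aS)-3,8-dihydroxy-6,8a-dimethyl-3-(propan-2-yl)-1,2,3,3a,4,5,8,8a-octahydroazulen-4-yl 4-(acetyloxy)benzoate
Product: 21 (3S,3aS,4S,8R,8aS)-4-{[4-(acetyloxy)benzoyl]oxy}-3-hydroxy-6,8a-dimethyl-3-(propan-2-yl)-1,2,3,3a,4,5,8,8a-octahydroazulen-8-yl (2E)-2-methylbut-2-enoate
Conditions: tigloyl chloride (3 equiv), pyridine, DMAP, CH2Cl2, 40 °C
Reagents that add atoms: (E)-2-methylbut-2-enoyl chloride, C/C=C(\C)C(Cl)=O
Why: Nucleophile-catalysed esterification through the acylpyridinium acylates the remaining secondary allylic C10 hydroxyl with retention, the tertiary C4 hydroxyl does not react, and the E-configured tiglate is the thermodynamically stable isomer.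

Step 17
Reactants: 21 (3S,3aS,4S,8R,8aS)-4-{[4-(acetyloxy)benzoyl]oxy}-3-hydroxy-6,8a-dimethyl-3-(propan-2-yl)-1,2,3,3a,4,5,8,8a-octahydroazulen-8-yl (2E)-2-methylbut-2-enoate
Product: 22 (3S,3aS,4S,8R,8aS)-3-hydroxy-4-[(4-hydroxybenzoyl)oxy]-6,8a-dimethyl-3-(propan-2-yl)-1,2,3,3a,4,5,8,8a-octahydroazulen-8-yl (2E)-2-methylbut-2-enoate
Conditions: NH4OAc (10 equiv), MeOH–H2O (4:1), 25 °C
Reagents that add atoms: none
Why: Chemoselective solvolysis (transesterification) of the phenolic acetate, whose phenoxide leaving group makes it far more labile than the benzoate and tiglate esters, releases the free phenol and the target.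

## Compound list

1 | ethyl (3R)-4-chloro-3-hydroxybutanoate | CCOC(=O)C[C@@H](O)CCl | starting material
2 | ethyl 2-[(2R)-oxiran-2-yl]acetate | CCOC(=O)C[C@@H]1CO1 | intermediate
3 | ethyl (3S)-3-hydroxy-5-methylhex-5-enoate | CCOC(=O)C[C@@H](O)CC(C)=C | intermediate
4 | (4R)-2,2-dimethyl-1,3-dioxolane-4-carbaldehyde | CC1(C)OC[C@H](C=O)O1 | starting material
5 | (4S)-4-ethynyl-2,2-dimethyl-1,3-dioxolane | CC1(C)OC[C@H](C#C)O1 | intermediate
6 | dimethyl{(1E)-2-[(4S)-2,2-dimethyl-1,3-dioxolan-4-yl]prop-1-en-1-yl}alumane | C[Al](C)/C=C(\C)[C@H]1COC(C)(C)O1 | intermediate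
7 | (2E)-3-[(4S)-2,2-dimethyl-1,3-dioxolan-4-yl]but-2-en-1-ol | OC/C=C(\C)[C@H]1COC(C)(C)O1 | intermediate
8 | (2E)-3-[(4S)-2,2-dimethyl-1,3-dioxolan-4-yl]but-2-en-1-yl (3S)-3-hydroxy-5-methylhex-5-enoate | C=C(C)C[C@H](O)CC(=O)OC/C=C(\C)[C@H]1COC(C)(C)O1 | intermediate
9 | (2S,3S)-2-{(2S)-2-[(4S)-2,2-dimethyl-1,3-dioxolan-4-yl]but-3-en-2-yl}-3-hydroxy-5-methylhex-5-enoic acid | OC(=O)[C@H]([C@@H](O)CC(C)=C)[C@](C)(C=C)[C@H]1COC(C)(C)O1 | intermediate
10 | (3S,4S)-3-{(2S)-2-[(4S)-2,2-dimethyl-1,3-dioxolan-4-yl]but-3-en-2-yl}-4-(2-methylprop-2-en-1-yl)oxetan-2-one | O=C1O[C@@H](CC(C)=C)[C@@H]1[C@](C)(C=C)[C@H]2COC(C)(C)O2 | intermediate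
11 | (4S,5S)-4-{(2S)-2-[(4S)-2,2-dimethyl-1,3-dioxolan-4-yl]but-3-en-2-yl}-5-hydroxy-2,7-dimethyloct-7-en-3-one | CC(C)C(=O)[C@H]([C@@H](O)CC(C)=C)[C@](C)(C=C)[C@H]1COC(C)(C)O1 | intermediate
12 | (3R,4S,5S)-4-{(2S)-2-[(4S)-2,2-dimethyl-1,3-dioxolan-4-yl]but-3-en-2-yl}-7-methyl-3-(propan-2-yl)octa-1,7-diene-3,5-diol | CC(C)[C@@](O)(C=C)[C@H]([C@@H](O)CC(C)=C)[C@](C)(C=C)[C@H]1COC(C)(C)O1 | intermediate
13 | (1R,4S,5S)-4-[(4S)-2,2-dimethyl-1,3-dioxolan-4-yl]-5-[(1S)-1-hydroxy-3-methylbut-3-en-1-yl]-4-methyl-1-(propan-2-yl)cyclopent-2-en-1-ol | CC(C)[C@@]1(O)C=C[C@](C)([C@H]2COC(C)(C)O2)[C@H]1[C@@H](O)CC(C)=C | intermediate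
14 | (1S)-1-{(1S,4R,5S)-4-hydroxy-5-[(1S)-1-hydroxy-3-methylbut-3-en-1-yl]-1-methyl-4-(propan-2-yl)cyclopent-2-en-1-yl}ethane-1,2-diol | CC(C)[C@@]1(O)C=C[C@](C)([C@H](O)CO)[C@H]1[C@@H](O)CC(C)=C | intermediate
15 | (2S)-2-hydroxy-2-{(1S,4R,5S)-4-hydroxy-5-[(1S)-1-hydroxy-3-methylbut-3-en-1-yl]-1-methyl-4-(propan-2-yl)cyclopent-2-en-1-yl}ethyl 4-methylbenzenesulfonate | CC(C)[C@@]1(O)C=C[C@](C)([C@H](O)COS(=O)(=O)c2ccc(C)cc2)[C@H]1[C@@H](O)CC(C)=C | intermediate
16 | (1R,4S,5S)-5-[(1S)-1-hydroxy-3-methylbut-3-en-1-yl]-4-methyl-4-[(2S)-oxiran-2-yl]-1-(propan-2-yl)cyclopent-2-en-1-ol | CC(C)[C@@]1(O)C=C[C@](C)([C@H]2CO2)[C@H]1[C@@H](O)CC(C)=C | intermediate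
17 | (1R,4S,5S)-5-[(1S)-1-hydroxy-3-methylbut-3-en-1-yl]-4-[(1R)-1-hydroxyprop-2-en-1-yl]-4-methyl-1-(propan-2-yl)cyclopent-2-en-1-ol | CC(C)[C@@]1(O)C=C[C@](C)([C@H](O)C=C)[C@H]1[C@@H](O)CC(C)=C | intermediate
18 | (3R,3aS,4S,8R,8aS)-6,8a-dimethyl-3-(propan-2-yl)-3,3a,4,5,8,8a-hexahydroazulene-3,4,8-triol | O[C@@H]1C=C(C)C[C@H](O)[C@@H]2[C@]1(C)C=C[C@]2(O)C(C)C | intermediate
19 | (3S,3aS,4S,8R,8aS)-6,8a-dimethyl-3-(propan-2-yl)-1,2,3,3a,4,5,8,8a-octahydroazulene-3,4,8-triol | O[C@@H]1C=C(C)C[C@H](O)[C@@H]2[C@]1(C)CC[C@]2(O)C(C)C | intermediate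
20 | (3S,3aS,4S,8R,8aS)-3,8-dihydroxy-6,8a-dimethyl-3-(propan-2-yl)-1,2,3,3a,4,5,8,8a-octahydroazulen-4-yl 4-(acetyloxy)benzoate | O[C@@H]1C=C(C)C[C@H](OC(=O)c3ccc(OC(C)=O)cc3)[C@@H]2[C@]1(C)CC[C@]2(O)C(C)C | intermediate
21 | (3S,3aS,4S,8R,8aS)-4-{[4-(acetyloxy)benzoyl]oxy}-3-hydroxy-6,8a-dimethyl-3-(propan-2-yl)-1,2,3,3a,4,5,8,8a-octahydroazulen-8-yl (2E)-2-methylbut-2-enoate | C/C=C(\C)C(=O)O[C@@H]1C=C(C)C[C@H](OC(=O)c3ccc(OC(C)=O)cc3)[C@@H]2[C@]1(C)CC[C@]2(O)C(C)C | intermediate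
22 | (3S,3aS,4S,8R,8aS)-3-hydroxy-4-[(4-hydroxybenzoyl)oxy]-6,8a-dimethyl-3-(propan-2-yl)-1,2,3,3a,4,5,8,8a-octahydroazulen-8-yl (2E)-2-methylbut-2-enoate (CNP0273650.6) | C/C=C(\C)C(=O)O[C@@H]1C=C(C)C[C@H](OC(=O)c2ccc(O)cc2)[C@@H]2[C@]1(C)CC[C@]2(O)C(C)C | target

## Step count and risks

Total step count: 17. Longest linear sequence: 15 steps (steps 1, 2, 5–17; the branch through steps 3 and 4 is equally long).

Steps most likely to fail:

Step 6 (dianionic Ireland–Claisen). The rearrangement must build a quaternary carbon next to a tertiary one, and the dianion may fragment by retro-aldol or lose anti selectivity on warming. The fallback gives up the chelate: setting out from 8, the C6 hydroxyl is silylated (TBSCl, imidazole) to the 3-O-tert-butyldimethylsilyl ether of ester 8 F1. Its Z-enolate, formed with LDA in THF–DMPU and trapped with TMSCl at −78 °C (same enolate geometry as in the chelate), rearranges as the silyl ketene acetal at 70 °C to the 3-O-silylated acid F2. HF·pyridine then removes the silyl group and the route is rejoined at 9.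

Step 8 (one-pot lactone opening and vinyl addition). The isopropyl ketone is hindered on both sides, so enolisation, reduction or retro-aldol may compete with vinyl addition. The fallback is stepwise with a different acyl donor: setting out from 10, the lactone is opened with the aluminium amide made from Me3Al and N,O-dimethylhydroxylamine hydrochloride to the β-hydroxy Weinreb amide F3. iPrMgCl converts this into ketone 11, which is isolated here. The less basic vinylcerium reagent (vinylMgBr, CeCl3, THF, −78 °C) then adds under the same chelation control, and the route is rejoined at 12.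

Step 14 (diimide reduction). The cyclopentene alkene is flanked by two fully substituted carbons, so its rate advantage over the trisubstituted C8=C9 alkene may be small. The fallback postpones the reduction and makes it hydroxyl-directed: setting out from 18, the C6 hydroxyl is acylated with 4-acetoxybenzoyl chloride to the dienyl 4-acetoxybenzoate F4, and the C10 hydroxyl is tigloylated to the diene diester F5. With C4–OH as the only free hydroxyl, hydrogenation with [Ir(cod)(PCy3)(py)]PF6 under H2 (1 atm, CH2Cl2, 0 °C) is steered to the adjacent C2=C3 bond, and the route is rejoined at 21.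

## Further compounds

F1 | step 6 | (2E)-3-[(4S)-2,2-dimethyl-1,3-dioxolan-4-yl]but-2-en-1-yl (3S)-3-[(tert-butyldimethylsilyl)oxy]-5-methylhex-5-enoate | C=C(C)C[C@H](O[Si](C)(C)C(C)(C)C)CC(=O)OC/C=C(\C)[C@H]1COC(C)(C)O1
F2 | step 6 | (2S,3S)-3-[(tert-butyldimethylsilyl)oxy]-2-{(2S)-2-[(4S)-2,2-dimethyl-1,3-dioxolan-4-yl]but-3-en-2-yl}-5-methylhex-5-enoic acid | OC(=O)[C@H]([C@@H](O[Si](C)(C)C(C)(C)C)CC(C)=C)[C@](C)(C=C)[C@H]1COC(C)(C)O1
F3 | step 8 | (2S,3S)-2-{(2S)-2-[(4S)-2,2-dimethyl-1,3-dioxolan-4-yl]but-3-en-2-yl}-3-hydroxy-N-methoxy-N,5-dimethylhex-5-enamide | CON(C)C(=O)[C@H]([C@@H](O)CC(C)=C)[C@](C)(C=C)[C@H]1COC(C)(C)O1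
F4 | step 14 | (3R,3aS,4S,8R,8aS)-3,8-dihydroxy-6,8a-dimethyl-3-(propan-2-yl)-3,3a,4,5,8,8a-hexahydroazulen-4-yl 4-(acetyloxy)benzoate | O[C@@H]1C=C(C)C[C@H](OC(=O)c3ccc(OC(C)=O)cc3)[C@@H]2[C@]1(C)C=C[C@]2(O)C(C)C
F5 | step 14 | (3R,3aS,4S,8R,8aS)-4-{[4-(acetyloxy)benzoyl]oxy}-3-hydroxy-6,8a-dimethyl-3-(propan-2-yl)-3,3a,4,5,8,8a-hexahydroazulen-8-yl (2E)-2-methylbut-2-enoate | C/C=C(\C)C(=O)O[C@@H]1C=C(C)C[C@H](OC(=O)c3ccc(OC(C)=O)cc3)[C@@H]2[C@]1(C)C=C[C@]2(O)C(C)C
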